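The readings were generated by integration with made-up constants.

Take Monday's run, the asked flask itself followed up to 30.0 h, and ask first how far its electrophile goes.

| flask | electrophile | nucleophile | free base | remark | time |
|---|---|---|---|---|---|
| Monday's | 0.20 M | 0.36 M | 0.060 M | the very flask that is asked about, followed so far |  |
| Friday's | 0.20 M | 0.36 M | 0.090 M | run made earlier |  |
| flask | 0.20 M | 0.360 M | 0.0600 M |  | 2.5 d |

| run | time / h | electrophile / % | target / % |
|---|---|---|---|
| Monday's | 2.50 | 87 | 8 |
| Monday's | 4.00 | 85 | 12 |
| Monday's | 6.00 | 79 | 20 |
| Monday's | 8.00 | 70 | 25 |
| Monday's | 12.0 | 60 | 32 |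
| Monday's | 20.0 | 43 | 36 |
| Monday's | 30.0 | 28 | 38 |
| Friday's | 2.00 | 92 | 7 |
| Friday's | 3.00 | 91 | 13 |
| Friday's | 4.00 | 82 | 14 |
| Friday's | 6.00 | 79 | 19 |
| Friday's | 10.0 | 65 | 24 |
| Friday's | 15.0 | 55 | 31 |
| Friday's | 25.0 | 35 | 39 |

(each reading ± 1.5 percentage points)

- part of the electrophile that has reacted at 2.5 d
- share of the unused nucleophile that is free and not bound as protonated nucleophile, at 2.5 d

- the earlier runs were read with a standard deviation of 1.5 percentage points
- the earlier runs do not show how much of nucleophile is bound; that part of a forecast is a guess

From 87 % to 28 % the logarithm of the electrophile falls at 0.0412 h⁻¹, and carrying that slope on to 2.5 d gives my estimate of 8.13 % left.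

Next, what does a lost electrophile spend? Between the last two readings electrophile falls from 43 % to 28 % while target rises from 36 % to 38 %, a differential selectivity of 0.133, which is a rough reading. I suppose two steps: one spends a nucleophile and makes target and acid set free, the other joins electrophile and target. Lost electrophile is then their sum and standing target their difference, so time drops out. With that selectivity I put target at 40.6 %, which gives 66.3 % of the electrophile charged: the making turnover, the mean of electrophile lost and target standing, here an estimated 0.133 M of nucleophile spent and acid set free.

Last, how much nucleophile stays free? I let free base take 0.0600 M of that acid. If nucleophile binds the remaining 0.0730 M out of its unused 0.227 M, 68.1 % stays free, so I commit to 91.9 % reacted and a free share above that.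

The forecast gives 92 % reacted and 40 % free, a free share lower than my floor, with the remark “Incomplete binding or less nucleophile consumption raises this”.

The flask gives 90.4 % reacted and 77.6 % free.

    electrophile + nucleophile → acid set free + target (k = 0.00190 M⁻¹ min⁻¹)
    nucleophile + acid set free ⇌ protonated nucleophile, settled at all times (K = 82.0 M⁻¹)
    acid set free + free base ⇌ salt of the base, settled at all times (K = 71000 M⁻¹)
    electrophile + target → side product (k = 0.00320 M⁻¹ min⁻¹)
    crystals ⇌ acid set free, rate k5*(cs5 - [acid set free]) while solid is left; crystals form when [acid set free] > cs5 (solubility = 2.40 mM, k = 0.00950 min⁻¹)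

In this flask free base is down to 0.491 % of its charge at 1.25 d, when the step to side product has 66 % of its turnover up to 2.5 d behind it. Of my 0.133 M, the flask at 2.50 d shows 0.0598 M as salt of the base, 0.0510 M as protonated nucleophile, 0.0184 M as crystals and 0.00352 M as acid set free. In the neighbour flask with 0.61 M of nucleophile, the same mean over its 1.82 % electrophile and 59.3 % target gives 0.157 M spent and a floor of 78.6 %, and its free share stands at 80.8 %.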